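**Strategy.** Everything rests on opening the eight-membered ring (ring A) into two four-carbon dienes by cutting the bond between the ring CH2 and the methyl-bearing CH and the bond between the α- and β-carbons of the butenolide (ring B). A nickel-catalysed intramolecular [4+4] cycloaddition makes both bonds in one operation and closes rings A and B together. It exploits the masked cycloocta-1,5-diene of ring A: the cyclopropane carbons and the acetoxy/side-chain carbons are its two alkenes, and the lactone O–CH2 and C=O atoms are the three-atom tether. The precursor is an acyclic tetraene: a 2-silyloxy diene bearing the citronellal-derived side chain, esterified with sorbic acid. The butenolide bond is made as a σ bond and dehydrogenated later.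

Key step: step 8

Remark (labels): ring A atoms are C-a (acetoxy carbon), C-b (CH2), C-c (methyl-bearing CH), C-d and C-e (cyclopropane CH, C-e next to the butenolide), C-f (butenolide α-carbon), C-g (butenolide β-carbon), C-h (side-chain-bearing CH); ring C is the cyclopropane; C-1′ is the side-chain stereocentre.

Remark (assumption): (R)-citronellal of high enantiopurity is taken as commercial and supplies C-1′, which no step touches.

Step 1
Reactants: 1 (R)-citronellal
Product: 2 N-tert-butyl aldimine of 1
Conditions: t-BuNH2, MgSO4, CH2Cl2, 0 °C to rt; used crude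
Reagents that add atoms: tert-butylamine, CC(C)(C)N
Why: Imine formation with a hindered primary amine gives the aldimine needed for a directed aldol reaction and leaves the β-stereocentre untouched.

Step 2
Reactants: 2 N-tert-butyl aldimine of 1; 3 (tert-butyldimethylsilyloxy)acetaldehyde
Product: 6 (2E)-4-(tert-butyldimethylsilyloxy)-2-[(2R)-6-methylhept-5-en-2-yl]but-2-enal, via lithium aza-enolate 4 (not isolated), via β-hydroxy imine 5 (not isolated)
Conditions: LiN(i-Pr)2, THF, 0 °C; 3, −78 °C; aq. oxalic acid, THF, rt
Reagents that add atoms: none
Why: Directed aldol condensation through the metalated aldimine is cross-selective because only the imine is deprotonated, and acid hydrolysis with loss of water should give the 2-substituted enal in its thermodynamic E form (CHO trans to CH2OTBS), the geometry the diene terminus C-g needs.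

Step 3
Reactants: 6 (E)-enal
Product: 7 (3E)-5-(tert-butyldimethylsilyloxy)-3-[(2R)-6-methylhept-5-en-2-yl]pent-3-en-2-ol (both carbinol epimers)
Conditions: MeMgBr, THF, −78 °C; H2O
Reagents that add atoms: methylmagnesium bromide, C[Mg]Br
Why: Grignard 1,2-addition to the enal supplies the carbon that becomes C-b; the new carbinol centre is unselective and is erased in step 4.

Step 4
Reactants: 7 allylic alcohol
Product: 8 (3E)-5-(tert-butyldimethylsilyloxy)-3-[(2R)-6-methylhept-5-en-2-yl]pent-3-en-2-one
Conditions: Dess–Martin periodinane, CH2Cl2, rt
Reagents that add atoms: none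
Why: Dess–Martin oxidation of the allylic alcohol gives the methyl enone without touching the silyl ether or the alkenes.

Step 5
Reactants: 8 silyl-protected enone
Product: 9 (3E)-5-hydroxy-3-[(2R)-6-methylhept-5-en-2-yl]pent-3-en-2-one
Conditions: HF·pyridine, THF/pyridine, 0 °C to rt
Reagents that add atoms: none
Why: Non-basic fluoride cleavage of the primary silyl ether avoids double-bond migration, and the E geometry holds the hydroxyl trans to the acetyl group so no cyclic hemiketal can form.

Step 6
Reactants: 9 hydroxy enone; 10 sorbic acid
Product: 11 (2E)-3-[(2R)-6-methylhept-5-en-2-yl]-4-oxopent-2-en-1-yl (2E,4E)-hexa-2,4-dienoate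
Conditions: EDC·HCl, DMAP (cat.), CH2Cl2, 0 °C to rt
Reagents that add atoms: none
Why: Carbodiimide (Steglich) esterification joins the two diene precursors through the atoms that become the lactone O–CH2 and C=O.

Step 7
Reactants: 11 keto ester
Product: 12 (2E)-4-(tert-butyldimethylsilyloxy)-3-[(2R)-6-methylhept-5-en-2-yl]penta-2,4-dien-1-yl (2E,4E)-hexa-2,4-dienoate
Conditions: TBSOTf, Et3N, CH2Cl2, −78 to 0 °C; used after filtration through basic alumina
Reagents that add atoms: tert-butyldimethylsilyl triflate, CC(C)(C)[Si](C)(C)OS(=O)(=O)C(F)(F)F
Why: Soft enolisation of the methyl ketone at its methyl group (silyl enol ether formation) gives the cross-conjugated 2-silyloxy diene that carries the future C-a oxygen, the ester being far less readily enolised under these conditions.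

Step 8
Reactants: 12 silyloxy tetraene ester
Product: 13 cis-fused cycloadduct: ring A as a cycloocta-1,5-diene (C-a=C-h silyl enol ether with OTBS on C-a and the side chain on C-h; C-d=C-e cis alkene), γ-lactone ring B fused at C-f/C-g, methyl on C-c; the hydrogens on C-c, C-f and C-g on one face
Conditions: Ni(COD)2 (10 mol %), (S)-BINOL-derived N,N-dimethylphosphoramidite (20 mol %), toluene (0.01 M), 60 °C
Reagents that add atoms: none
Why: Zerovalent nickel binds both dienes and couples the tethered termini C-g and C-f by oxidative cyclisation (five-membered closure that makes ring B as a saturated γ-lactone), and the resulting bis(allyl) divalent nickel then joins the distal termini C-b and C-c by reductive elimination, closing ring A as a cis,cis-cycloocta-1,5-diene. The closest known reaction type is the nickel-catalysed intramolecular [4+4] cycloaddition of two 1,3-dienes joined by a three-atom tether, which gives cis-fused bicyclo[6.3.0]undecadienes. C-g and C-f come out cis because of the short tether (both are erased in step 14); C-c is set relative to C-f by the E,E geometry of the sorbate, which reacts suprafacially in its s-cis form and so places the methyl cis to the lactone carbonyl carbon. The sense of these centres relative to the remote C-1′ cannot be secured by the substrate and is assigned to the chiral ligand, the antipode being taken if the mismatched series prevails. The step needs [4+4] closure ahead of nickel-catalysed [4+2] closure and of ionisation of the dienyl ester; the electron-rich/electron-poor diene pair, the three-atom tether and a π-acidic phosphoramidite favour the former.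

Step 9
Reactants: 13 cycloadduct
Product: 14 cyclopropane (ring C on C-d/C-e, its CH2 trans to the C-c methyl and to the lactone carbonyl carbon on C-f); silyl enol ether and lactone unchanged
Conditions: CH2N2 (excess, Et2O), Pd(OAc)2 (5 mol %), Et2O, 0 °C
Reagents that add atoms: diazomethane, C=[N+]=[N-]
Why: Palladium-catalysed diazomethane cyclopropanation is sterically governed and should take the cis-disubstituted ring alkene in preference to the tetrasubstituted enol ether and the trisubstituted side-chain alkene, delivering CH2 to the face opposite the two allylic substituents (C-c methyl and lactone carbon) that flank the alkene on the same side.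

Step 10
Reactants: 14 cyclopropanated silyl enol ether
Product: 16 keto lactone (ketone at C-a; side chain on C-h trans to the lactone CH2 on C-g), via tetrabutylammonium enolate 15 (not isolated)
Conditions: Bu4NF, AcOH, THF, 0 °C; then DBU (0.2 equiv), CH2Cl2, rt
Reagents that add atoms: none
Why: Fluoride desilylation releases the enolate, which is protonated to the ketone, and amidine-base equilibration at the acidic α-carbon C-h should place the side chain trans to the neighbouring lactone CH2 (thermodynamic control) while the far less acidic lactone α-centre stays cis-fused.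

Step 11
Reactants: 16 keto lactone
Product: 17 alcohol (C-a hydroxyl cis to the side chain on C-h)
Conditions: LiBH(s-Bu)3, THF, −78 °C; AcOH
Reagents that add atoms: none
Why: The bulky borohydride reduces the ketone and not the lactone at low temperature and should attack the face opposite the adjacent side chain, giving the alcohol cis to it (substrate-controlled ketone reduction).

Step 12
Reactants: 17 alcohol
Product: 18 acetate
Conditions: Ac2O, DMAP (cat.), pyridine, CH2Cl2, rt
Reagents that add atoms: acetic anhydride, CC(=O)OC(C)=O
Why: DMAP-catalysed acetylation of the secondary alcohol installs the acetoxy group with retention at C-a.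

Step 13
Reactants: 18 acetate
Product: 19 α-phenylselanyl lactone (SePh on C-f, cis to the hydrogen on C-g)
Conditions: LiN(SiMe3)2, THF, −78 °C; PhSeSePh, HMPA, −78 to −40 °C; AcOH
Reagents that add atoms: diphenyl diselenide, c1ccc(cc1)[Se][Se]c1ccccc1
Why: The lactone α-hydrogen is several pK units more acidic than the acetate α-hydrogens, so the silylamide should enolise only the lactone, and selenenylation with the diselenide (which does not add to the side-chain alkene) occurs on the convex face of the cis-fused enolate, cis to the C-g hydrogen.

Step 14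
Reactants: 19 α-phenylselanyl lactone
Product: 21 butenolide (C-f=C-g) carrying the (2R)-6-methylhept-5-en-2-yl side chain, via selenoxide 20 (not isolated)
Conditions: H2O2 (30 %, excess), pyridine, CH2Cl2, 0 °C to rt
Reagents that add atoms: none
Why: Selenoxide syn-elimination can only run toward the cis hydrogen on C-g (the other β-carbon is a cyclopropane CH), which gives the tetrasubstituted butenolide alkene and removes the two transient fusion stereocentres; excess oxidant scavenges the selenenic acid before it can add to the side-chain alkene.

Step 15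
Reactants: 21 butenolide
Product: 22 target CNP0205234.1
Conditions: O2, visible light, tetraphenylporphyrin (cat.), CH2Cl2, 0 °C
Reagents that add atoms: dioxygen (as singlet oxygen), O=O
Why: Schenck ene reaction of singlet oxygen with the only electron-rich alkene puts oxygen on the dimethyl-substituted carbon with hydrogen transfer from the allylic CH2 and gives the (E)-allylic tertiary hydroperoxide; the regioisomeric secondary hydroperoxide from methyl hydrogen abstraction is expected as a co-product and is separated by chromatography.

**Compound list**

1 | (R)-citronellal, (3R)-3,7-dimethyloct-6-enal | O=CC[C@H](C)CCC=C(C)C | starting material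
2 | (1E,3R)-N-tert-butyl-3,7-dimethyloct-6-en-1-imine | CC(C)(C)/N=C/C[C@H](C)CCC=C(C)C | intermediate
3 | (tert-butyldimethylsilyloxy)acetaldehyde | O=CCO[Si](C)(C)C(C)(C)C | starting material
4 | lithium aza-enolate of 2 (C=C geometry not defined) | [Li]N(C(C)(C)C)C=C[C@H](C)CCC=C(C)C | intermediate
5 | β-hydroxy imine aldol adduct (two new centres as a mixture) | CC(C)(C)/N=C/C(C(O)CO[Si](C)(C)C(C)(C)C)[C@H](C)CCC=C(C)C | intermediate
6 | (2E)-4-(tert-butyldimethylsilyloxy)-2-[(2R)-6-methylhept-5-en-2-yl]but-2-enal | O=C/C(=C/CO[Si](C)(C)C(C)(C)C)[C@H](C)CCC=C(C)C | intermediate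
7 | (3E)-5-(tert-butyldimethylsilyloxy)-3-[(2R)-6-methylhept-5-en-2-yl]pent-3-en-2-ol (carbinol epimers) | CC(O)/C(=C/CO[Si](C)(C)C(C)(C)C)[C@H](C)CCC=C(C)C | intermediate
8 | (3E)-5-(tert-butyldimethylsilyloxy)-3-[(2R)-6-methylhept-5-en-2-yl]pent-3-en-2-one | CC(=O)/C(=C/CO[Si](C)(C)C(C)(C)C)[C@H](C)CCC=C(C)C | intermediate
9 | (3E)-5-hydroxy-3-[(2R)-6-methylhept-5-en-2-yl]pent-3-en-2-one | CC(=O)/C(=C/CO)[C@H](C)CCC=C(C)C | intermediate
10 | sorbic acid, (2E,4E)-hexa-2,4-dienoic acid | C/C=C/C=C/C(=O)O | starting material
11 | (2E)-3-[(2R)-6-methylhept-5-en-2-yl]-4-oxopent-2-en-1-yl (2E,4E)-hexa-2,4-dienoate | CC(=O)/C(=C/COC(=O)/C=C/C=C/C)[C@H](C)CCC=C(C)C | intermediate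
12 | (2E)-4-(tert-butyldimethylsilyloxy)-3-[(2R)-6-methylhept-5-en-2-yl]penta-2,4-dien-1-yl (2E,4E)-hexa-2,4-dienoate | C=C(O[Si](C)(C)C(C)(C)C)/C(=C/COC(=O)/C=C/C=C/C)[C@H](C)CCC=C(C)C | intermediate
13 | cis-fused [4+4] cycloadduct (silyl enol ether C-a=C-h, cis alkene C-d=C-e, γ-lactone at C-f/C-g, C-c methyl cis to the lactone carbonyl carbon) | CC(C)(C)[Si](C)(C)OC1=C([C@H](C)CCC=C(C)C)[C@@H]2COC(=O)[C@@H]2/C=C\[C@H](C)C1 | intermediate
14 | cyclopropanated silyl enol ether (ring C CH2 trans to the C-c methyl) | CC(C)(C)[Si](C)(C)OC1=C([C@H](C)CCC=C(C)C)[C@@H]2COC(=O)[C@@H]2[C@H]3C[C@H]3[C@H](C)C1 | intermediate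
15 | tetrabutylammonium enolate of 16 | [O-]C1=C([C@H](C)CCC=C(C)C)[C@@H]2COC(=O)[C@@H]2[C@H]3C[C@H]3[C@H](C)C1.CCCC[N+](CCCC)(CCCC)CCCC | intermediate
16 | keto lactone (ketone at C-a, side chain on C-h trans to the lactone CH2) | O=C1[C@@H]([C@H](C)CCC=C(C)C)[C@@H]2COC(=O)[C@@H]2[C@H]3C[C@H]3[C@H](C)C1 | intermediate
17 | hydroxy lactone (C-a hydroxyl cis to the side chain) | O[C@H]1[C@@H]([C@H](C)CCC=C(C)C)[C@@H]2COC(=O)[C@@H]2[C@H]3C[C@H]3[C@H](C)C1 | intermediate
18 | acetoxy lactone | CC(=O)O[C@H]1[C@@H]([C@H](C)CCC=C(C)C)[C@@H]2COC(=O)[C@@H]2[C@H]3C[C@H]3[C@H](C)C1 | intermediate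
19 | α-phenylselanyl lactone (SePh on C-f) | CC(=O)O[C@H]1[C@@H]([C@H](C)CCC=C(C)C)[C@@H]2COC(=O)[C@]2([Se]c4ccccc4)[C@H]3C[C@H]3[C@H](C)C1 | intermediate
20 | selenoxide of 19 (selenium centre as a mixture) | CC(=O)O[C@H]1[C@@H]([C@H](C)CCC=C(C)C)[C@@H]2COC(=O)[C@]2([Se](=O)c4ccccc4)[C@H]3C[C@H]3[C@H](C)C1 | intermediate
21 | butenolide with the (2R)-6-methylhept-5-en-2-yl side chain | CC(=O)O[C@H]1[C@@H]([C@H](C)CCC=C(C)C)C2=C(C(=O)OC2)[C@H]3C[C@H]3[C@H](C)C1 | intermediate
22 | CNP0205234.1, butenolide with the (2R,4E)-6-hydroperoxy-6-methylhept-4-en-2-yl side chain | CC(=O)O[C@H]1[C@@H]([C@H](C)C/C=C/C(C)(C)OO)C2=C(C(=O)OC2)[C@H]3C[C@H]3[C@H](C)C1 | target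

Total steps: 15. Longest linear sequence: 15 steps (1 to 22).

**Steps most likely to fail**

Step 8 (key step). The ligand may not discriminate the two diene faces relative to the remote C-1′ centre, so that both ring series form. Fallback: catalyst control is given up and the two series are resolved later as diastereomers. Setting out from 12, Ni(COD)2 (10 mol %) with PPh3 (20 mol %) in toluene at 60 °C should give 13 together with the ring-diastereomeric cycloadduct F1 (C-c, C-f and C-g inverted). The pair is carried through steps 9 and 10, giving beside 14 the ring-diastereomeric cyclopropane F2 and beside 16 the ring-diastereomeric keto lactone F3. At the ketone stage the ring centre C-h adjoins C-1′, so the two series should separate on silica gel, and the route is rejoined at 16.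

Step 15. Hydrogen abstraction from the cis methyl group competes with abstraction from the CH2, so the ene reaction is poorly regioselective. Fallback: setting out from 21, hydroxyselenation with benzeneselenenic acid made in the flask (PhSeSePh, H2O2, MgSO4, CH2Cl2, 0 °C) should put the hydroxyl on the dimethyl-substituted carbon and give the β-hydroxy selenide F5. Oxidation with excess H2O2 then triggers a selenoxide elimination that can only run toward the CH2 and gives the (E)-tertiary allylic alcohol F6. Acid-catalysed perhydrolysis (50 % H2O2, H2SO4 cat., Et2O, 0 °C) through the tertiary allyl cation returns to the route at 22.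

Step 11. Hydride may be delivered to the other face of the ketone, because the face opposite the side chain carries the β-substituents on C-c and C-g. Fallback: setting out from 16, the reduction would then give the C-a epimeric alcohol F4. Mitsunobu esterification with acetic acid (PPh3, diisopropyl azodicarboxylate, AcOH, toluene, 0 °C to rt) inverts C-a and gives the acetate directly, so the route is rejoined at 18.

**Further compounds**

F1 | step 8 | ring-diastereomeric cycloadduct (C-c, C-f, C-g inverted relative to 13) | CC(C)(C)[Si](C)(C)OC1=C([C@H](C)CCC=C(C)C)[C@H]2COC(=O)[C@H]2/C=C\[C@@H](C)C1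
F2 | step 8 | ring-diastereomeric cyclopropane (all ring centres inverted relative to 14) | CC(C)(C)[Si](C)(C)OC1=C([C@H](C)CCC=C(C)C)[C@H]2COC(=O)[C@H]2[C@@H]3C[C@@H]3[C@@H](C)C1
F3 | step 8 | ring-diastereomeric keto lactone (all ring centres inverted relative to 16) | O=C1[C@H]([C@H](C)CCC=C(C)C)[C@H]2COC(=O)[C@H]2[C@@H]3C[C@@H]3[C@@H](C)C1
F4 | step 11 | C-a epimeric alcohol of 17 | O[C@@H]1[C@@H]([C@H](C)CCC=C(C)C)[C@@H]2COC(=O)[C@@H]2[C@H]3C[C@H]3[C@H](C)C1
F5 | step 15 | β-hydroxy selenide of 21 (selenide carbon as a mixture) | CC(=O)O[C@H]1[C@@H]([C@H](C)CC([Se]c4ccccc4)C(C)(C)O)C2=C(C(=O)OC2)[C@H]3C[C@H]3[C@H](C)C1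
F6 | step 15 | (E)-tertiary allylic alcohol | CC(=O)O[C@H]1[C@@H]([C@H](C)C/C=C/C(C)(C)O)C2=C(C(=O)OC2)[C@H]3C[C@H]3[C@H](C)C1
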